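## The problem

The target **15** is a flavone, a 2-aryl-4H-chromen-4-one in which ring A and ring C share the C4a–C8a bond and ring B is attached at C2. It has no stereocenter, so the task is one of regiochemistry and oxygen density, not of configuration. Ring A is hexasubstituted: C5, C6, C7 and C8 carry methoxyl groups, C8a carries O1 and C4a carries the C4 carbonyl, so every ring A oxygen has to be in place before or while ring C is formed. Ring C adds a seventh oxygen at C3, the only one that comes from neither aryl building block, and it sits between the carbonyl group and a twisted, ortho-substituted aryl group. Ring B is a 2,4-dimethoxyphenyl group with strongly nucleophilic C3' and C5' positions, so any electrophile used after ring B is present must find a faster partner. The sensitive sites are the methyl ethers next to a carbonyl group (cleaved by strong Lewis acids), C2 of the pyranone (a vinylogous ester carbon that hard nucleophiles attack with ring opening) and the penta-oxygenated arene (oxidized to quinones). The enabling feature is that C4a is flanked on both sides by oxygen-bearing carbons, C5 and C8a: a pentamethoxyphenyl ketone is therefore symmetric about its ketone-bearing carbon, either ortho methoxyl can become O1, and closing O1–C2 onto an alkyne with an iodine electrophile leaves a handle exactly at C3.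

## Retrosynthesis

**C3–OMe.** The C3–O bond of **15** is cut first, back to the 3-iodochromone **14**. Placing this oxygen last means that no α-methoxy ketone or enol ether has to be carried through organolithium and oxidation steps. The forward reaction is a CuI-catalyzed etherification of a vinyl iodide with methanol, which must be faster than attack of methoxide at C2.

**O1–C2 (ring C).** In **14** the O1–C2 bond and the C3–I bond are cut together, with return of a methyl group to O1. This leads to the ynone **12**, 3-(2,4-dimethoxyphenyl)-1-(pentamethoxyphenyl)prop-2-yn-1-one. Cutting C4–C4a (acylation of a pentaoxygenated arene) or C2–C1' (cross-coupling on a preformed chromone) would leave the crowded ring A chromone to be made separately. The O1–C2 cut gives an acyclic precursor that already holds every carbon of the target, and its pentamethoxyphenyl group removes any question of which oxygen closes the ring. The forward reaction has to close in the 6-endo mode and spare ring B.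

**C4–C(alkyne).** The ynone **12** is cut between the carbonyl carbon and the alkyne, through the propargylic alcohol **11**, to pentamethoxybenzaldehyde **7** and the lithium acetylide **10** of alkyne **9**. Acetylide addition followed by oxidation is preferred to an acyl Sonogashira coupling, which would require **7** to be oxidized further and then activated at a carbonyl carbon flanked by two ortho substituents. Aldehyde **7** is reached directly by formylation.

**Alkyne carbon.** Alkyne **9** is cut at the triple bond to 2,4-dimethoxybenzaldehyde **8** and a one-carbon homologation. This is a single mild step and avoids a halogenation and cross-coupling sequence on the electron-rich ring.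

**Ring A.** Aldehyde **7** is cut at its formyl carbon to pentamethoxybenzene **5**, whose only ring hydrogen lies between two methoxyl groups and is removed by n-BuLi to give aryllithium **6**. Arene **5** is cut at one O–CH3 bond to phenol **4**. The C–O bond of **4** goes back to 1,2,3,4-tetramethoxybenzene **1** by ortho-lithiation to aryllithium **2**, borylation to boronate **3** and oxidation. Arene **1** has two equivalent hydrogens, so no regiochemical choice arises in this sequence.

## Roads not taken

Alternative 1: The cut is at O1–C8a and C4–C4a, by insertion of an aryne into the carboxyl group of a cinnamic acid. CsF would release 3,4,5,6-tetramethoxybenzyne A2 from 3,4,5,6-tetramethoxy-2-(trimethylsilyl)phenyl triflate A1. The carboxylate of (Z)-3-(2,4-dimethoxyphenyl)-2-methoxyprop-2-enoic acid A3 would add to A2 through oxygen, and the aryl anion so formed would take over the acyl group to give the 2'-hydroxy-α-methoxychalcone A4. A later oxidative cyclization of A4 would close O1–C2 and give **15**.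
- Merits: the C3 methoxyl is present from the start, so no late C–O coupling is needed. The aryne A2 is symmetric, and ring B never meets a halogen electrophile.
- Weak points: A1 needs a longer preparation than aldehyde **7**, namely bromination of phenol **4**, O-silylation, lithiation with silyl migration to carbon, and triflation. A3 must be made as a single alkene isomer. A tetra-oxygenated aryne such as A2 is hindered and electron-rich, so plain O-arylation without acyl transfer is a real competitor. The key step closes no ring, so A4 still has to be cyclized.
- Comparison: this road is better in how it handles the C3 oxygen. The chosen plan sets against it two simple fragments, a key step that forms ring C itself, and only one uncertain step after it.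

Alternative 2: The cut is at the C6–O and C8–O bonds of an intact flavonol skeleton, bought as morin A5. Partial methylation of A5 would give the 5-hydroxy tetramethyl ether A6, and bromination of A6 would give the 6,8-dibromide A7. In the key step A7 would be treated with NaOMe and CuBr in hot MeOH and DMF, so that both bromines are exchanged for methoxyl and 2-(2,4-dimethoxyphenyl)-5-hydroxy-3,6,7,8-tetramethoxychromone A8 results. Methylation of the chelated hydroxyl of A8 would finish **15**.
- Merits: about four steps from a cheap natural product, with the carbon skeleton and the C3 oxygen purchased.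
- Weak points: the bromination of A6 must choose C6 and C8 of ring A over C5' and C3' of ring B, which is a resorcinol dimethyl ether of comparable nucleophilicity. Any extra bromine in A7 would end as an extra methoxyl in a product that is hard to separate from A8. Hot methoxide also tests ring C.
- Comparison: in step count this road is clearly better (about four steps against eight). The chosen plan sets against it regiochemical certainty: every ring A oxygen is fixed by a symmetric arene, and the one electrophilic halogenation has an alkyne as the preferred partner.

Alternative 3: The cut is at C1'–C2' and C5'–C6' of ring B. 2-Ethynyl-3,5,6,7,8-pentamethoxychromone A9 and 1,1-dimethoxy-3-(trimethylsilyloxy)buta-1,3-diene A10 would combine in a Diels–Alder reaction. Loss of methanol after the cycloaddition would aromatize ring B, desilylation would give the 4'-phenol A11, and methylation of A11 would give **15**.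
- Merits: the substitution pattern of ring B is dictated by the polarity of diene A10, ring B is never exposed to an electrophile, and the approach is attractive for varying ring B.
- Weak points: A9 already contains the hexasubstituted ring A, the pyranone and the C3 methoxyl, so the hard part of the problem is only moved into its preparation. The alkyne of A9 is activated only as a vinylogous ynone through a C2=C3 bond that carries a donor methoxyl, so a slow cycloaddition is expected. The C2=C3 bond may itself compete as dienophile, and A11 needs a further methylation.
- Comparison: this road is the better one for ring B analogs. For this target the chosen plan is more direct, since it draws both aryl rings from simple arenes and forms ring C and the C3 handle in one step.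

Key step: step 7

Assumption: 1,2,3,4-tetramethoxybenzene **1** is taken as a catalogue compound.

## Route

Step 1
Reactants: 1 1,2,3,4-tetramethoxybenzene
Product: 4 2,3,4,5-tetramethoxyphenol, via (2,3,4,5-tetramethoxyphenyl)lithium 2 (not isolated), via dimethyl (2,3,4,5-tetramethoxyphenyl)boronate 3 (not isolated)
Conditions: n-BuLi (1.1 equiv), TMEDA, THF, 0 °C; B(OMe)3, −78 °C to rt; AcOH, 30% H2O2, 0 °C
Reagents that add atoms: hydrogen peroxide, OO (phenol oxygen of 4); n-butyllithium, [Li]CCCC (lithium of 2 only); trimethyl borate, COB(OC)OC (B(OMe)2 group of 3 only)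
Why: Directed ortho-metalation; the two ring hydrogens of 1 are equivalent and each lies ortho to a methoxyl, so one aryllithium should form. Borylation and peroxide oxidation (1,2-shift of the aryl group from boron to oxygen) then convert C–Li into C–OH in the same flask.

Step 2
Reactants: 4 2,3,4,5-tetramethoxyphenol
Product: 5 pentamethoxybenzene
Conditions: MeI, K2CO3, acetone, reflux
Reagents that add atoms: iodomethane, CI
Why: Williamson ether synthesis on a phenoxide; the molecule has no other nucleophilic site.

Step 3
Reactants: 5 pentamethoxybenzene
Product: 7 pentamethoxybenzaldehyde, via (pentamethoxyphenyl)lithium 6 (not isolated)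
Conditions: n-BuLi (1.1 equiv), TMEDA, THF, 0 °C; DMF, 0 °C to rt; aq HCl
Reagents that add atoms: N,N-dimethylformamide, CN(C)C=O (formyl group of 7); n-butyllithium, [Li]CCCC (lithium of 6 only)
Why: Directed ortho-metalation and formylation; the single ring hydrogen of 5 lies between two methoxyl groups and should be removed cleanly, and the aryllithium adds to DMF to give the aldehyde on hydrolysis.

Step 4
Reactants: 8 2,4-dimethoxybenzaldehyde
Product: 9 1-ethynyl-2,4-dimethoxybenzene
Conditions: dimethyl (1-diazo-2-oxopropyl)phosphonate, K2CO3, MeOH, 0 °C to rt
Reagents that add atoms: dimethyl (1-diazo-2-oxopropyl)phosphonate (Ohira–Bestmann reagent), COP(=O)(OC)C(=[N+]=[N-])C(C)=O (terminal alkyne carbon)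
Why: Seyferth–Gilbert homologation in the Ohira–Bestmann variant; methanolysis releases the diazomethylphosphonate anion, olefination gives a diazoalkene, and loss of N2 with 1,2-hydrogen shift gives the terminal alkyne. The aldehyde is not enolizable and tolerates the mild carbonate base.

Step 5
Reactants: 9 1-ethynyl-2,4-dimethoxybenzene, 7 pentamethoxybenzaldehyde
Product: 11 rac-3-(2,4-dimethoxyphenyl)-1-(pentamethoxyphenyl)prop-2-yn-1-ol, via lithium (2,4-dimethoxyphenyl)acetylide 10 (not isolated)
Conditions: 9, n-BuLi, THF, −78 °C; then 7, −78 to 0 °C; aq NH4Cl
Reagents that add atoms: n-butyllithium, [Li]CCCC (lithium of 10 only)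
Why: 1,2-Addition of a lithium acetylide to a non-enolizable aldehyde; the linear nucleophile should reach the carbonyl group between the two ortho methoxyls. The carbinol center forms as a racemate and is removed in step 6.

Step 6
Reactants: 11 rac-3-(2,4-dimethoxyphenyl)-1-(pentamethoxyphenyl)prop-2-yn-1-ol
Product: 12 3-(2,4-dimethoxyphenyl)-1-(pentamethoxyphenyl)prop-2-yn-1-one
Conditions: activated MnO2 (excess), CH2Cl2, rt
Reagents that add atoms: none
Why: MnO2 oxidation of a secondary alcohol that is both benzylic and propargylic; the neutral heterogeneous conditions should avoid ionization of the electron-rich carbinol.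

Step 7
Reactants: 12 3-(2,4-dimethoxyphenyl)-1-(pentamethoxyphenyl)prop-2-yn-1-one
Product: 14 2-(2,4-dimethoxyphenyl)-3-iodo-5,6,7,8-tetramethoxy-4H-chromen-4-one, via 1-methylchromenium chloride 13 (not isolated)
Conditions: ICl (1.1 equiv), CH2Cl2, −78 °C; aq Na2S2O3
Reagents that add atoms: iodine monochloride, ClI
Why: ICl delivers I+ to the alkyne of 12, and the iodonium ion opens toward the alkyne carbon that carries ring B, because positive charge there is benzylic to the 2,4-dimethoxyphenyl donor and remote from the carbonyl group. The oxygen of an ortho methoxyl of ring A attacks this carbon anti to iodine, which forms O1–C2 and closes ring C in the 6-endo-dig mode to give the methyloxonium chloride 13. Chloride then cleaves the O–CH3 bond of 13 by SN2 attack, so chloromethane leaves and the neutral 3-iodochromone 14 remains with iodine on C3. The closest known reaction type is the ICl-induced iodocyclization of ortho-methoxyaryl alkynyl ketones to 3-iodochromones and 3-iodoflavones, applied here to a ketone with two ortho methoxyls. No stereocenter is formed. The step needs attack at the aryl-bearing carbon and not at the carbonyl-bearing carbon, which would lead by 5-exo closure to an iodoaurone or, through the 2'-methoxyl of ring B in a 5-endo mode, to a 3-iodobenzofuran; the polarization of the ynone by the donor aryl group and the acceptor carbonyl secures this. It also needs the alkyne to react before C5' of ring B, which about one equivalent of ICl added at −78 °C should ensure, while ring A has no free C–H. Which ortho methoxyl reacts is of no consequence, because the ketone-bearing carbon lies on the symmetry axis of the pentamethoxyphenyl group and either closure leads to the 5,6,7,8-tetramethoxy arrangement.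

Step 8
Reactants: 14 2-(2,4-dimethoxyphenyl)-3-iodo-5,6,7,8-tetramethoxy-4H-chromen-4-one
Product: 15 2-(2,4-dimethoxyphenyl)-3,5,6,7,8-pentamethoxy-4H-chromen-4-one
Conditions: CuI (10 mol %), 1,10-phenanthroline (20 mol %), Cs2CO3, MeOH–toluene, 90 °C, sealed tube
Reagents that add atoms: methanol, CO
Why: Ullmann-type C–O coupling of a vinyl iodide with an aliphatic alcohol; a phenanthroline-ligated monovalent copper methoxide should insert into the C3–I bond and release the enol ether by reductive elimination. The carbonate base keeps the concentration of free methoxide low, which protects C2 of the pyranone.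

## Compound list

1 | 1,2,3,4-tetramethoxybenzene | COc1ccc(OC)c(OC)c1OC | starting material
2 | (2,3,4,5-tetramethoxyphenyl)lithium | [Li]c1cc(OC)c(OC)c(OC)c1OC | intermediate
3 | dimethyl (2,3,4,5-tetramethoxyphenyl)boronate | COB(OC)c1cc(OC)c(OC)c(OC)c1OC | intermediate
4 | 2,3,4,5-tetramethoxyphenol | COc1cc(O)c(OC)c(OC)c1OC | intermediate
5 | pentamethoxybenzene | COc1cc(OC)c(OC)c(OC)c1OC | intermediate
6 | (pentamethoxyphenyl)lithium | [Li]c1c(OC)c(OC)c(OC)c(OC)c1OC | intermediate
7 | pentamethoxybenzaldehyde | COc1c(OC)c(OC)c(C=O)c(OC)c1OC | intermediate
8 | 2,4-dimethoxybenzaldehyde | COc1ccc(C=O)c(OC)c1 | starting material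
9 | 1-ethynyl-2,4-dimethoxybenzene | COc1ccc(C#C)c(OC)c1 | intermediate
10 | lithium (2,4-dimethoxyphenyl)acetylide | [Li]C#Cc1ccc(OC)cc1OC | intermediate
11 | rac-3-(2,4-dimethoxyphenyl)-1-(pentamethoxyphenyl)prop-2-yn-1-ol (racemic carbinol) | COc1ccc(C#CC(O)c2c(OC)c(OC)c(OC)c(OC)c2OC)c(OC)c1 | intermediate
12 | 3-(2,4-dimethoxyphenyl)-1-(pentamethoxyphenyl)prop-2-yn-1-one | COc1ccc(C#CC(=O)c2c(OC)c(OC)c(OC)c(OC)c2OC)c(OC)c1 | intermediate
13 | 2-(2,4-dimethoxyphenyl)-3-iodo-5,6,7,8-tetramethoxy-1-methyl-4-oxo-4H-chromen-1-ium chloride | COc1ccc(C2=C(I)C(=O)c3c(OC)c(OC)c(OC)c(OC)c3[O+]2C)c(OC)c1.[Cl-] | intermediate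
14 | 2-(2,4-dimethoxyphenyl)-3-iodo-5,6,7,8-tetramethoxy-4H-chromen-4-one | COc1ccc(-c2oc3c(OC)c(OC)c(OC)c(OC)c3c(=O)c2I)c(OC)c1 | intermediate
15 | 2-(2,4-dimethoxyphenyl)-3,5,6,7,8-pentamethoxy-4H-chromen-4-one (CNP0276152.0) | COc1ccc(-c2oc3c(OC)c(OC)c(OC)c(OC)c3c(=O)c2OC)c(OC)c1 | target

## Step count and risks

Total steps: 8. Longest linear sequence: 7 steps (steps 1, 2, 3, 5, 6, 7 and 8, from **1**); the alkyne branch (step 4) joins at step 5.

**Step 7 (key step).** The likely failure is loss of chemoselectivity: iodination of ring B at C5', or closure through the carbonyl-bearing alkyne carbon, competes with the 6-endo closure, because ring B is a resorcinol dimethyl ether with its own ortho methoxyl. The fallback builds the pyranone without a halonium ion and places iodine by deprotonation. It sets out from **5** and **8**. Friedel–Crafts acetylation of **5** with AcCl and AlCl3, which also cleaves the methoxyl ortho to the new ketone through chelation, should give 1-(2-hydroxy-3,4,5,6-tetramethoxyphenyl)ethanone F1. Claisen–Schmidt condensation of F1 with **8** (KOH, EtOH) should give (E)-3-(2,4-dimethoxyphenyl)-1-(2-hydroxy-3,4,5,6-tetramethoxyphenyl)prop-2-en-1-one F2. Oxidative cyclization with catalytic I2 in hot DMSO should give 2-(2,4-dimethoxyphenyl)-5,6,7,8-tetramethoxy-4H-chromen-4-one F3. Lithiation of F3 at C3 with lithium diisopropylamide at −78 °C and quenching with I2 should give **14**, where the route is rejoined.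

**Step 8.** The likely failure is that reductive loss of iodine, or addition of methoxide at C2 with opening of ring C, outruns C–O bond formation at the hindered C3. The fallback reverses the polarity at C3 and sets out from **14**. Iodine–magnesium exchange with i-PrMgCl·LiCl in THF at −40 °C should give [2-(2,4-dimethoxyphenyl)-5,6,7,8-tetramethoxy-4-oxo-4H-chromen-3-yl]magnesium chloride F4. Trapping with B(OMe)3 should give dimethyl [2-(2,4-dimethoxyphenyl)-5,6,7,8-tetramethoxy-4-oxo-4H-chromen-3-yl]boronate F5. Oxidation in the same flask with H2O2 and AcOH should give 2-(2,4-dimethoxyphenyl)-3-hydroxy-5,6,7,8-tetramethoxy-4H-chromen-4-one F6. O-Methylation of F6 (MeI, K2CO3, acetone) comes back to the route at **15**.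

**Step 1.** The likely failures are incomplete metalation, since the methoxyl next to the C–H bond is twisted by its neighbor and directs weakly, and over-oxidation of the electron-rich phenol toward a quinone during the peroxide stage. The fallback replaces the organolithium by electrophilic substitution and sets out from **1**. Vilsmeier–Haack formylation (POCl3, DMF) should give 2,3,4,5-tetramethoxybenzaldehyde F7. Baeyer–Villiger oxidation with mCPBA should give 2,3,4,5-tetramethoxyphenyl formate F8. Methanolysis (K2CO3, MeOH) returns to the route at **4**.

**Step 6.** The likely failures are slow conversion of the hindered carbinol, or ionization of the electron-rich benzylic propargylic alcohol on the oxide surface followed by Meyer–Schuster rearrangement. The fallback reaches the ketone oxidation state directly and sets out from **9** and **5**. Deprotonation of **9** to **10** and acylation with N-methoxy-N-methylcarbamoyl chloride should give the Weinreb amide 3-(2,4-dimethoxyphenyl)-N-methoxy-N-methylprop-2-ynamide F9. Addition of aryllithium **6**, made from **5** as in step 3, to F9 should give **12** directly, where the route is rejoined.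

## Further compounds

F1 | step 7 | 1-(2-hydroxy-3,4,5,6-tetramethoxyphenyl)ethanone | CC(=O)c1c(O)c(OC)c(OC)c(OC)c1OC
F2 | step 7 | (E)-3-(2,4-dimethoxyphenyl)-1-(2-hydroxy-3,4,5,6-tetramethoxyphenyl)prop-2-en-1-one | COc1ccc(/C=C/C(=O)c2c(O)c(OC)c(OC)c(OC)c2OC)c(OC)c1
F3 | step 7 | 2-(2,4-dimethoxyphenyl)-5,6,7,8-tetramethoxy-4H-chromen-4-one | COc1ccc(-c2cc(=O)c3c(OC)c(OC)c(OC)c(OC)c3o2)c(OC)c1
F4 | step 8 | [2-(2,4-dimethoxyphenyl)-5,6,7,8-tetramethoxy-4-oxo-4H-chromen-3-yl]magnesium chloride | COc1ccc(-c2oc3c(OC)c(OC)c(OC)c(OC)c3c(=O)c2[Mg]Cl)c(OC)c1
F5 | step 8 | dimethyl [2-(2,4-dimethoxyphenyl)-5,6,7,8-tetramethoxy-4-oxo-4H-chromen-3-yl]boronate | COB(OC)c1c(-c2ccc(OC)cc2OC)oc2c(OC)c(OC)c(OC)c(OC)c2c1=O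
F6 | step 8 | 2-(2,4-dimethoxyphenyl)-3-hydroxy-5,6,7,8-tetramethoxy-4H-chromen-4-one | COc1ccc(-c2oc3c(OC)c(OC)c(OC)c(OC)c3c(=O)c2O)c(OC)c1
F7 | step 1 | 2,3,4,5-tetramethoxybenzaldehyde | COc1cc(C=O)c(OC)c(OC)c1OC
F8 | step 1 | 2,3,4,5-tetramethoxyphenyl formate | COc1cc(OC=O)c(OC)c(OC)c1OC
F9 | step 6 | 3-(2,4-dimethoxyphenyl)-N-methoxy-N-methylprop-2-ynamide | COc1ccc(C#CC(=O)N(C)OC)c(OC)c1
A1 | alternative 1 | 3,4,5,6-tetramethoxy-2-(trimethylsilyl)phenyl trifluoromethanesulfonate | COc1c(OC)c(OC)c(OS(=O)(=O)C(F)(F)F)c([Si](C)(C)C)c1OC
A2 | alternative 1 | 3,4,5,6-tetramethoxybenzyne | COC1=C(OC)C(OC)=C(OC)C#C1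
A3 | alternative 1 | (Z)-3-(2,4-dimethoxyphenyl)-2-methoxyprop-2-enoic acid | COc1ccc(/C=C(\OC)C(=O)O)c(OC)c1
A4 | alternative 1 | (Z)-3-(2,4-dimethoxyphenyl)-1-(2-hydroxy-3,4,5,6-tetramethoxyphenyl)-2-methoxyprop-2-en-1-one | COc1ccc(/C=C(\OC)C(=O)c2c(O)c(OC)c(OC)c(OC)c2OC)c(OC)c1
A5 | alternative 2 | morin, 2-(2,4-dihydroxyphenyl)-3,5,7-trihydroxy-4H-chromen-4-one | O=c1c(O)c(-c2ccc(O)cc2O)oc2cc(O)cc(O)c12
A6 | alternative 2 | 2-(2,4-dimethoxyphenyl)-5-hydroxy-3,7-dimethoxy-4H-chromen-4-one | COc1ccc(-c2oc3cc(OC)cc(O)c3c(=O)c2OC)c(OC)c1
A7 | alternative 2 | 6,8-dibromo-2-(2,4-dimethoxyphenyl)-5-hydroxy-3,7-dimethoxy-4H-chromen-4-one | COc1ccc(-c2oc3c(Br)c(OC)c(Br)c(O)c3c(=O)c2OC)c(OC)c1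
A8 | alternative 2 | 2-(2,4-dimethoxyphenyl)-5-hydroxy-3,6,7,8-tetramethoxy-4H-chromen-4-one | COc1ccc(-c2oc3c(OC)c(OC)c(OC)c(O)c3c(=O)c2OC)c(OC)c1
A9 | alternative 3 | 2-ethynyl-3,5,6,7,8-pentamethoxy-4H-chromen-4-one | C#Cc1oc2c(OC)c(OC)c(OC)c(OC)c2c(=O)c1OC
A10 | alternative 3 | 1,1-dimethoxy-3-(trimethylsilyloxy)buta-1,3-diene | COC(OC)=CC(=C)O[Si](C)(C)C
A11 | alternative 3 | 2-(4-hydroxy-2-methoxyphenyl)-3,5,6,7,8-pentamethoxy-4H-chromen-4-one | COc1cc(O)ccc1-c1oc2c(OC)c(OC)c(OC)c(OC)c2c(=O)c1OC
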